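The numbers of this flask were drawn at random within sensible limits; the run is a simulation.

Start from a ratio: the rate of the direct step from E and G to E.G over the rate of the step that E.G itself assists. Both steps use E and G at the same concentrations, so these cancel and the ratio is c×/c(E.G). Here c× is the crossover concentration, 0.0286 M at 0 °C, the c(E.G) at which the two paths run level. Below it the direct step seeds the flask; above it autocatalysis leads.

    E + G + E.G → 2 E.G (k1 = 0.0063 M⁻² s⁻¹, Ea1 = 40.0 kJ mol⁻¹)
    Q ⇌ G, rate k2*(csat - [G]) (k2 = 7.8 × 10⁻⁴ s⁻¹, csat = 140 mM)
    G + E.G → G.E.G (k3 = 0.0010 M⁻¹ s⁻¹, Ea3 = 49.0 kJ mol⁻¹)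
    E + G → E.G (k4 = 1.8 × 10⁻⁴ M⁻¹ s⁻¹, Ea4 = 71.0 kJ mol⁻¹)
    (constants at 0 °C)

all flasks: E 0.50 M; Q 140 mM (held); time 1.0 h

| flask | temperature |
|---|---|
| Monday's | 30 °C |
| Tuesday's | 0 °C |

- the best flask by amount of E.G, in percent of the E charged; "all alike" if 1.5 percentage points covers them all (Monday's / Tuesday's / all alike)
- amount of E.G at the end, in percent of the E charged, Monday's
- amount of E.G at the end, in percent of the E charged, Tuesday's

- at the start none of G is dissolved
- the list of constants is for 0 °C, to be carried to other temperatures by the activation energies

You take over Tuesday's flask. It starts with E and no dissolved G, and Q fills G towards 140 mM with a time of 21.4 min. Freeze c(E) at its charge and let c(G) follow that filling curve. The assisted growth then has the exponent 1.06 over the hour, and c(E.G) equals c× times that exponential less one. So I reckon 10.7% of the charge when you come, with the loss to G.E.G left out. That stands above c×, so expect the assisted path ahead by then.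

Leave the bath alone. Between 0 °C and 30 °C the direct step gains a factor 22 and the assisted one 5.7, so in Monday's flask c× is 0.110 M. I can't freeze c(G) there, so I commit to no figure for Monday's flask; both paths to E.G run faster in it than in Tuesday's, so I expect Monday's flask ahead.

The forecast says Monday's, with 34% for Monday's flask and 7% for Tuesday's, where “autocatalysis barely gets going”. My Tuesday figure stands above its own.

The simulation gives Monday's, with 33.6% and 7.27%. In Tuesday's flask the direct path used G at 7.0 times the assisted rate at 0.286 h and at 0.79 times it at 1.00 h, which is c× over the c(E.G) then standing, 0.786. In Tuesday's flask left until 4.0 h, E.G stands at 39.2% of the charge, and c× puts the direct path at 0.146 of the assisted rate.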